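**Plan**
1. Retrosynthetic cuts: C11–O (aryl ether), C9=C11 (then C9–H), C1–C10 (ring A, key step), C2–C3 (vinyl addition), C8–CH3, C10–CH3 and C4–C5.
2. Enabling feature: the C3 ketone of ring A lies 1,5 to a carbonyl placed at C9 (C3–C2–C1–C10–C9), and quaternary C10 is the α-carbon of that ketone, so C1–C10 is a Michael bond.
3. Forward: cyclohexenone becomes ring B; the C4 side chain and both α-methyls are added, the ester is turned into a vinyl ketone, ring A is closed, then C11 and the coumarin are attached.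
4. The C8 methyl is put in before ring closure, so that in the resulting dione the C9 carbonyl is far more hindered than C3 and the two ketones can be told apart.
5. Stereochemistry: C5 from a chiral oxazaborolidinium catalyst; C10 from C5 in the ring closure (cis fusion); C9 from convex-face hydroboration of the C7=C8–C9=C11 diene.
6. Drimane numbering is used for the bicycles (ring A = C1–C5, C10; ring B = C5–C10; C11 on C9); β is the face of the C10 methyl. The target is 5β-H, 10β-CH3, 9β-H (5S,9R,10S).

Key step: step 8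

Assumption: the (S)-oxazaborolidinium catalyst is taken to give the (1S)-adduct 3; if the sense of induction is the opposite, the (R)-catalyst is used and nothing else changes.

**Step 1**
Reactants: 1 cyclohex-2-en-1-one; 2 1-methoxy-2-methyl-1-(trimethylsilyloxy)prop-1-ene
Product: 3 methyl 2-methyl-2-[(1S)-3-(trimethylsilyloxy)cyclohex-2-en-1-yl]propanoate
Conditions: (S)-3,3-diphenyl-1-(2-methylphenyl)tetrahydro-1H,3H-pyrrolo[1,2-c][1,3,2]oxazaborole (20 mol %) + HN(SO2CF3)2 (20 mol %), Ph3PO (25 mol %), toluene, −20 °C; non-aqueous work-up (concentration, filtration through Et3N-deactivated silica)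
Reagents that add atoms: none
Why: Catalytic enantioselective Mukaiyama–Michael addition, in which the boron-bound enone is attacked on its open face and silyl transfer (Ph3PO suppressing achiral silyl-cation catalysis) should leave the enol ether regiospecifically at C1–C2 with the new centre S.

**Step 2**
Reactants: 3 methyl 2-methyl-2-[(1S)-3-(trimethylsilyloxy)cyclohex-2-en-1-yl]propanoate
Product: 5 methyl 2-methyl-2-[(1S,2R)-2-methyl-3-oxocyclohexyl]propanoate, via benzyltrimethylammonium enolate 4 (not isolated)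
Conditions: MeI (5 equiv), PhCH2NMe3F (anhydrous, 1.2 equiv), 4 Å molecular sieves, THF, 0 °C → rt
Reagents that add atoms: iodomethane, CI
Why: Fluoride-triggered regiospecific enolate alkylation, in which desilylation frees the enolate only at the former C1–C2 position and methylation anti to the bulky neighbouring substituent should give the trans ketone while the α-quaternary ester stays inert.

**Step 3**
Reactants: 5 methyl 2-methyl-2-[(1S,2R)-2-methyl-3-oxocyclohexyl]propanoate
Product: 7 methyl 2-[(1S,2R)-2,4-dimethyl-3-oxocyclohexyl]-2-methylpropanoate (C4 epimers), via lithium enolate 6 (not isolated)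
Conditions: LiN(i-Pr)2 (1.05 equiv), THF, −78 °C; MeI, −78 → −20 °C
Reagents that add atoms: iodomethane, CI
Why: Kinetic enolate alkylation, in which the amide base removes the less hindered ring-methylene proton and MeI installs the future C8 methyl; the new centre is epimerisable and later becomes sp2, so its configuration does not matter.

**Step 4**
Reactants: 7 methyl 2-[(1S,2R)-2,4-dimethyl-3-oxocyclohexyl]-2-methylpropanoate
Product: 8 (2R,3S)-3-(1-hydroxy-2-methylpropan-2-yl)-2,6-dimethylcyclohexan-1-ol (C1 and C6 epimers)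
Conditions: LiAlH4 (2 equiv), THF, 0 °C → rt; NaOH/H2O work-up
Reagents that add atoms: none
Why: LiAlH4 reduction of the hindered ester and of the ketone, which avoids a ketal on the crowded 2,6-dimethyl ketone; the carbinol epimers converge in the next step.

**Step 5**
Reactants: 8 (2R,3S)-3-(1-hydroxy-2-methylpropan-2-yl)-2,6-dimethylcyclohexan-1-ol
Product: 9 2-[(1S,2R)-2,4-dimethyl-3-oxocyclohexyl]-2-methylpropanal (C4 epimers)
Conditions: (COCl)2, Me2SO, CH2Cl2, −78 °C; Et3N, −78 → 0 °C
Reagents that add atoms: none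
Why: Swern oxidation of both alcohols; the aldehyde has no α-hydrogen and so cannot enolise.

**Step 6**
Reactants: 9 2-[(1S,2R)-2,4-dimethyl-3-oxocyclohexyl]-2-methylpropanal; 10 vinylmagnesium bromide
Product: 11 (2R,3S)-3-(3-hydroxy-2-methylpent-4-en-2-yl)-2,6-dimethylcyclohexan-1-one (carbinol and C6 epimers)
Conditions: CH2=CHMgBr (1.1 equiv), THF, −78 °C; aq. NH4Cl
Reagents that add atoms: none
Why: Chemoselective Grignard 1,2-addition, in which the aldehyde should react at −78 °C while the α,α′-disubstituted ketone with a β-quaternary neighbour does not.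

**Step 7**
Reactants: 11 (2R,3S)-3-(3-hydroxy-2-methylpent-4-en-2-yl)-2,6-dimethylcyclohexan-1-one
Product: 12 (2R,3S)-2,6-dimethyl-3-(2-methyl-3-oxopent-4-en-2-yl)cyclohexan-1-one (C6 epimers)
Conditions: Dess–Martin periodinane, NaHCO3, CH2Cl2, 0 °C → rt
Reagents that add atoms: none
Why: Dess–Martin oxidation of the allylic alcohol under buffered, non-nucleophilic conditions, which should give the vinyl ketone without conjugate addition.

**Step 8**
Reactants: 12 (2R,3S)-2,6-dimethyl-3-(2-methyl-3-oxopent-4-en-2-yl)cyclohexan-1-one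
Product: 13 (4aR,8aS)-2,5,5,8a-tetramethyl-3,4,4a,7,8,8a-hexahydronaphthalene-1,6(2H,5H)-dione, i.e. cis-4,4,8,10-tetramethyldecalin-3,9-dione (5β-H, 10β-CH3; C8 epimers)
Conditions: KOt-Bu (0.2 equiv), t-BuOH–THF (1:4), 0.01 M, 0 °C → rt; aq. NH4Cl
Reagents that add atoms: none
Why: Catalytic tert-butoxide equilibrates the ketone enolates of 12, the C9=C10 enolate adds through C10 to the unsubstituted vinyl terminus C1, and t-BuOH protonates the resulting C3 enolate and returns the base; this is an intramolecular Michael addition, closest to the known base-mediated cyclisations of 2-methylcyclohexanones onto tethered enones that give cis-fused angular-methyl decalones. Ring A closes 6-endo-trig at the enone, with the enolate double bond exocyclic to the new ring. The only new stereocentre, C10, is set by C5: the C4–C3–C2 tether can reach C10 only on the face to which it is attached, and bonding perpendicular to the enolate plane puts C1 axial on ring B while C4 stays equatorial, so the C10 methyl ends syn to C5–H (cis fusion, 5R,10S). The step needs attack by C10 and not by C8, conjugate and not carbonyl addition, and retention at C5; the C8 enolate can only form an eight-membered ring or a strained bicyclo[2.2.2]octanol by reversible aldol addition to C3, both of which revert, while the 1,5-diketone is the thermodynamic sink. High dilution and sub-stoichiometric base at or below room temperature should hold back vinyl ketone oligomerisation and retro-Michael cleavage of C4–C5, which would erode C5.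

**Step 9**
Reactants: 13 cis-4,4,8,10-tetramethyldecalin-3,9-dione
Product: 14 cis-3,3-(ethylenedioxy)-4,4,8,10-tetramethyldecalin-9-one (5R,10S; C8 epimers)
Conditions: Me3SiOCH2CH2OSiMe3 (1.3 equiv), Me3SiOSO2CF3 (5 mol %), CH2Cl2, −78 → −20 °C; pyridine quench
Reagents that add atoms: 1,2-bis(trimethylsilyloxy)ethane, C[Si](C)(C)OCCO[Si](C)(C)C
Why: Noyori ketalisation under kinetic control, in which the C3 carbonyl has a free methylene neighbour whereas the C9 carbonyl lies between a quaternary and a tertiary carbon and should not react.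

**Step 10**
Reactants: 14 cis-3,3-(ethylenedioxy)-4,4,8,10-tetramethyldecalin-9-one
Product: 16 cis-3,3-(ethylenedioxy)-4,4,8,10-tetramethyl-9-(trimethylsilyloxy)decal-8-ene, via lithium enolate 15 (not isolated)
Conditions: LiN(i-Pr)2 (1.5 equiv), THF, −78 → 0 °C; Me3SiCl, Et3N, −78 °C → rt
Reagents that add atoms: chlorotrimethylsilane, C[Si](C)(C)Cl
Why: Enolate O-silylation; the C9 ketone can enolise only toward C8, so a single tetrasubstituted silyl enol ether should form.

**Step 11**
Reactants: 16 cis-3,3-(ethylenedioxy)-4,4,8,10-tetramethyl-9-(trimethylsilyloxy)decal-8-ene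
Product: 17 cis-3,3-(ethylenedioxy)-4,4,8,10-tetramethyldecal-7-en-9-one (5R,10S)
Conditions: Pd(OAc)2 (1.1 equiv), MeCN–CH2Cl2, rt → 40 °C
Reagents that add atoms: none
Why: Saegusa–Ito oxidation, in which the palladium enolate bonded at C8 should undergo β-hydride elimination toward the ring methylene C7 to give the endocyclic conjugated enone.

**Step 12**
Reactants: 17 cis-3,3-(ethylenedioxy)-4,4,8,10-tetramethyldecal-7-en-9-one
Product: 18 cis-3,3-(ethylenedioxy)-4,4,8,10-tetramethyl-9-methylidenedecal-7-ene (5S,10S)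
Conditions: (C5H5)2Ti(μ-CH2)(μ-Cl)Al(CH3)2 (Tebbe reagent, 2 equiv), pyridine (cat.), THF–toluene, −40 °C → rt; aq. NaOH
Reagents that add atoms: Tebbe reagent (supplies CH2), C[Al-]1(C)C[Ti]([Cl+]1)(C1C=CC=C1)C1C=CC=C1
Why: Tebbe methylenation; the small, non-basic titanium methylidene should convert the hindered, γ-enolisable enone carbonyl into the exocyclic C9=C11 alkene without isomerisation.

**Step 13**
Reactants: 18 cis-3,3-(ethylenedioxy)-4,4,8,10-tetramethyl-9-methylidenedecal-7-ene
Product: 20 (5S,9R,10S)-3,3-(ethylenedioxy)-5β,9β-drim-7-en-11-ol, via B-alkyl-9-borabicyclononane 19 (not isolated)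
Conditions: 9-borabicyclo[3.3.1]nonane (dimer, 1.5 equiv B–H), THF, 0 → 60 °C; then NaOH (3 M), H2O2 (30 %), 0 °C → rt
Reagents that add atoms: hydrogen peroxide, OO
Why: Hydroboration–oxidation of a conjugated diene at its 1,1-disubstituted terminus puts boron on C11 and hydrogen on C9; in either half-chair of ring B the concave α face of C9 is screened (by axial C1 or by the axial quaternary C4), so syn addition from the convex β face should place C9–H cis to the C10 methyl and C11 trans to it, while the trisubstituted C7=C8 bond is too hindered to react.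

**Step 14**
Reactants: 20 (5S,9R,10S)-3,3-(ethylenedioxy)-5β,9β-drim-7-en-11-ol; 21 umbelliferone (7-hydroxy-2H-chromen-2-one)
Product: 22 7-{[(5S,9R,10S)-3,3-(ethylenedioxy)-5β,9β-drim-7-en-11-yl]oxy}-2H-chromen-2-one
Conditions: 21 (1.3 equiv), PPh3, i-PrO2CN=NCO2i-Pr, THF, 0 °C → rt
Reagents that add atoms: none
Why: Mitsunobu etherification, in which the acidic phenol displaces the activated primary C11 oxyphosphonium group without touching C9.

**Step 15**
Reactants: 22 7-{[(5S,9R,10S)-3,3-(ethylenedioxy)-5β,9β-drim-7-en-11-yl]oxy}-2H-chromen-2-one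
Product: 23 7-{[(1R,4aS,8aS)-2,5,5,8a-tetramethyl-6-oxo-1,4,4a,5,6,7,8,8a-octahydronaphthalen-1-yl]methoxy}-2H-chromen-2-one (CNP0262399.3)
Conditions: HCl (1 M aq.), THF, rt
Reagents that add atoms: water, O
Why: Acid-catalysed ketal hydrolysis, fast for the strained ketal next to the gem-dimethyl carbon; dilute acid at room temperature should leave the aryl ether, the lactone and the C7=C8 position intact.

**Compound list**
1 | cyclohex-2-en-1-one | O=C1C=CCCC1 | starting material
2 | 1-methoxy-2-methyl-1-(trimethylsilyloxy)prop-1-ene | COC(O[Si](C)(C)C)=C(C)C | starting material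
3 | methyl 2-methyl-2-[(1S)-3-(trimethylsilyloxy)cyclohex-2-en-1-yl]propanoate | COC(=O)C(C)(C)[C@H]1CCCC(O[Si](C)(C)C)=C1 | intermediate
4 | benzyltrimethylammonium enolate of methyl 2-methyl-2-[(1S)-3-oxocyclohexyl]propanoate (enolate toward the substituted carbon) | COC(=O)C(C)(C)[C@H]1CCCC([O-])=C1.C[N+](C)(C)Cc1ccccc1 | intermediate
5 | methyl 2-methyl-2-[(1S,2R)-2-methyl-3-oxocyclohexyl]propanoate | COC(=O)C(C)(C)[C@H]1CCCC(=O)[C@@H]1C | intermediate
6 | lithium enolate of 5 toward the ring methylene | COC(=O)C(C)(C)[C@H]1CCC=C([O-])[C@@H]1C.[Li+] | intermediate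
7 | methyl 2-[(1S,2R)-2,4-dimethyl-3-oxocyclohexyl]-2-methylpropanoate (C4 epimers) | COC(=O)C(C)(C)[C@H]1CCC(C)C(=O)[C@@H]1C | intermediate
8 | (2R,3S)-3-(1-hydroxy-2-methylpropan-2-yl)-2,6-dimethylcyclohexan-1-ol (C1 and C6 epimers) | CC1CC[C@H](C(C)(C)CO)[C@@H](C)C1O | intermediate
9 | 2-[(1S,2R)-2,4-dimethyl-3-oxocyclohexyl]-2-methylpropanal (C4 epimers) | CC1CC[C@H](C(C)(C)C=O)[C@@H](C)C1=O | intermediate
10 | vinylmagnesium bromide | C=C[Mg]Br | starting material
11 | (2R,3S)-3-(3-hydroxy-2-methylpent-4-en-2-yl)-2,6-dimethylcyclohexan-1-one (carbinol and C6 epimers) | CC1CC[C@H](C(C)(C)C(O)C=C)[C@@H](C)C1=O | intermediate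
12 | (2R,3S)-2,6-dimethyl-3-(2-methyl-3-oxopent-4-en-2-yl)cyclohexan-1-one (C6 epimers) | CC1CC[C@H](C(C)(C)C(=O)C=C)[C@@H](C)C1=O | intermediate
13 | (4aR,8aS)-2,5,5,8a-tetramethyl-3,4,4a,7,8,8a-hexahydronaphthalene-1,6(2H,5H)-dione (cis-4,4,8,10-tetramethyldecalin-3,9-dione; C8 epimers) | CC1CC[C@@H]2C(C)(C)C(=O)CC[C@]2(C)C1=O | intermediate
14 | cis-3,3-(ethylenedioxy)-4,4,8,10-tetramethyldecalin-9-one (5R,10S; C8 epimers) | CC1CC[C@@H]2C(C)(C)C3(OCCO3)CC[C@]2(C)C1=O | intermediate
15 | lithium C8–C9 enolate of 14 | CC1=C([O-])[C@@]2(C)CCC3(OCCO3)C(C)(C)[C@H]2CC1.[Li+] | intermediate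
16 | cis-3,3-(ethylenedioxy)-4,4,8,10-tetramethyl-9-(trimethylsilyloxy)decal-8-ene | CC1=C(O[Si](C)(C)C)[C@@]2(C)CCC3(OCCO3)C(C)(C)[C@H]2CC1 | intermediate
17 | cis-3,3-(ethylenedioxy)-4,4,8,10-tetramethyldecal-7-en-9-one (5R,10S) | CC1=CC[C@@H]2C(C)(C)C3(OCCO3)CC[C@]2(C)C1=O | intermediate
18 | cis-3,3-(ethylenedioxy)-4,4,8,10-tetramethyl-9-methylidenedecal-7-ene (5S,10S) | CC1=CC[C@@H]2C(C)(C)C3(OCCO3)CC[C@]2(C)C1=C | intermediate
19 | B-[(5S,9R,10R)-3,3-(ethylenedioxy)-5β,9β-drim-7-en-11-yl]-9-borabicyclo[3.3.1]nonane | CC1=CC[C@@H]2C(C)(C)C3(OCCO3)CC[C@]2(C)[C@@H]1CB1C2CCCC1CCC2 | intermediate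
20 | (5S,9R,10S)-3,3-(ethylenedioxy)-5β,9β-drim-7-en-11-ol | CC1=CC[C@@H]2C(C)(C)C3(OCCO3)CC[C@]2(C)[C@@H]1CO | intermediate
21 | umbelliferone (7-hydroxy-2H-chromen-2-one) | O=c1ccc2ccc(O)cc2o1 | starting material
22 | 7-{[(5S,9R,10S)-3,3-(ethylenedioxy)-5β,9β-drim-7-en-11-yl]oxy}-2H-chromen-2-one | CC1=CC[C@@H]2C(C)(C)C3(OCCO3)CC[C@]2(C)[C@@H]1COc1ccc2ccc(=O)oc2c1 | intermediate
23 | 7-{[(1R,4aS,8aS)-2,5,5,8a-tetramethyl-6-oxo-1,4,4a,5,6,7,8,8a-octahydronaphthalen-1-yl]methoxy}-2H-chromen-2-one | CC1=CC[C@@H]2C(C)(C)C(=O)CC[C@]2(C)[C@@H]1COc1ccc2ccc(=O)oc2c1 | target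

**Step count**
Total: 15 steps. Longest linear sequence: 15 steps (1 → 23).

**Steps most likely to fail**

Step 13. The borane may not discriminate well between the two faces of C9=C11 if the two ring-B half-chairs react at similar rates, which would give the wrong configuration at C9. The fallback sets out from 14 and comes back at 20. Ketone 14 is converted with KN(SiMe3)2 and PhN(SO2CF3)2 (THF, −78 → 0 °C) into the C8=C9 enol triflate F1. Methoxycarbonylation (Pd(OAc)2/PPh3, reduced in the flask to the zerovalent palladium catalyst, CO 1 atm, MeOH, Et3N, DMF, 60 °C) gives the conjugated methyl ester F2. γ-Deprotonation at the ring methylene C7 with LiN(i-Pr)2 in THF–(Me2N)3PO at −78 °C, then kinetic C9 protonation of the dienolate by a hindered phenol, gives the deconjugated ester F3. LiAlH4 reduction then leads to 20. Here the proton donor can be varied in size, and an unwanted C9 epimer can be returned to the same dienolate by renewed deprotonation.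

Step 8. The vinyl ketone may oligomerise or add intermolecularly faster than ring A closes, and prolonged base may cleave C4–C5 by retro-Michael reaction. The fallback sets out from 9 and comes back at 13. Aldehyde 9 is treated with CH2=C(SiMe3)MgBr (THF, −78 °C) to give the α-silyl allylic alcohol F4, and Dess–Martin oxidation gives the α-trimethylsilyl vinyl ketone F5. Silicon stabilises the α-carbanion formed in the conjugate addition and suppresses polymerisation. The same KOt-Bu/t-BuOH–THF conditions should close ring A to the 2-silyl dione F6, which the alkoxide desilylates in the same flask to 13.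

Step 9. The ketalisation may fail to distinguish the two hindered carbonyls, either reacting sluggishly at C3 or partly at C9. The fallback sets out from 13 and comes back at 17, and differentiates the ketones electronically. Double enolisation and silylation (LiN(i-Pr)2 2.5 equiv, Me3SiCl) gives the bis(silyl enol ether) F7. Pd(OAc)2 (2.2 equiv) gives the Δ1,Δ7-dienedione F8. Hydrogenation with RhCl(PPh3)3 (H2 1 atm, benzene) saturates only the disubstituted C1=C2 bond to give the Δ7-ene-3,9-dione F9. Ketalisation as in step 9 then occurs at the saturated C3 ketone and not at the conjugated, hindered C9 enone, which gives 17.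

**Further compounds**
F1 | step 13 | cis-3,3-(ethylenedioxy)-4,4,8,10-tetramethyldecal-8-en-9-yl trifluoromethanesulfonate | CC1=C(OS(=O)(=O)C(F)(F)F)[C@@]2(C)CCC3(OCCO3)C(C)(C)[C@H]2CC1
F2 | step 13 | methyl cis-3,3-(ethylenedioxy)-5β-drim-8-en-11-oate | CC1=C(C(=O)OC)[C@@]2(C)CCC3(OCCO3)C(C)(C)[C@H]2CC1
F3 | step 13 | methyl (5S,9R,10S)-3,3-(ethylenedioxy)-5β,9β-drim-7-en-11-oate | CC1=CC[C@@H]2C(C)(C)C3(OCCO3)CC[C@]2(C)[C@@H]1C(=O)OC
F4 | step 8 | (2R,3S)-3-[3-hydroxy-2-methyl-4-(trimethylsilyl)pent-4-en-2-yl]-2,6-dimethylcyclohexan-1-one | CC1CC[C@H](C(C)(C)C(O)C(=C)[Si](C)(C)C)[C@@H](C)C1=O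
F5 | step 8 | (2R,3S)-2,6-dimethyl-3-[2-methyl-3-oxo-4-(trimethylsilyl)pent-4-en-2-yl]cyclohexan-1-one | CC1CC[C@H](C(C)(C)C(=O)C(=C)[Si](C)(C)C)[C@@H](C)C1=O
F6 | step 8 | cis-4,4,8,10-tetramethyl-2-(trimethylsilyl)decalin-3,9-dione | CC1CC[C@@H]2C(C)(C)C(=O)C([Si](C)(C)C)C[C@]2(C)C1=O
F7 | step 9 | cis-4,4,8,10-tetramethyl-3,9-bis(trimethylsilyloxy)decala-2,8-diene | CC1=C(O[Si](C)(C)C)[C@@]2(C)CC=C(O[Si](C)(C)C)C(C)(C)[C@H]2CC1
F8 | step 9 | cis-4,4,8,10-tetramethyldecala-1,7-diene-3,9-dione | CC1=CC[C@@H]2C(C)(C)C(=O)C=C[C@]2(C)C1=O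
F9 | step 9 | cis-4,4,8,10-tetramethyldecal-7-ene-3,9-dione | CC1=CC[C@@H]2C(C)(C)C(=O)CC[C@]2(C)C1=O
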